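**Retrosynthetic overview**

1. Atoms are numbered as in the target SMILES (C1…O32); ring A is the δ-lactone C2–O4–C5–C7=C8–C9, ring B the cyclohexane C9–C10–C11–C12–C21–C22, and the cage is the bicyclo[2.2.2]octane (bridgeheads C14, C25) plus the cyclopentane C12–C21–C20–C18–C25.
2. Feature used: the lactone CH2 (C26) sits on quaternary bridgehead C25, γ to carboxyl C28 through C30, and is the only γ carbon that bears hydrogen (C12, C14 and C18 are quaternary). The γ-lactone C25–C26–O27–C28–C30 is therefore closed last, by carboxylate-directed C–H oxygenation of a native C26 methyl in acid 23.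
3. Acid 23 comes from cage β-keto ester 20 (C31 reduction, silylation, ester demethylation). Cage 20 comes from an intramolecular Diels–Alder reaction of the dienone diene C14=C31–C30=C25 with the exocyclic alkene C12=C13, which forms C13–C14 and C12–C25 and closes both cage carbocycles.
4. The C18–C20 bond is made by dearomative Michael addition of benzoate 3 to ring B enone 13. C12 methylenation then freezes C21, and only afterwards is ring A closed (ester to CMe2–O acrylate, then ring-closing metathesis at C7=C8), because the bulky CMe2 arm would otherwise bias C21 toward the wrong epimer.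
5. Ring order: B (from methyl 2-oxocyclohexane-1-carboxylate; C9 by asymmetric allylation, C22 by chelation-controlled methyl addition), then dienone coupling, then A, then the two cage rings, then the γ-lactone.

Key step: step 18

Assumption: the sense of induction of the Trost ligand (step 3) and of BINAP (step 15) is taken from the usual empirical models; if either proves opposite, the antipodal ligand is used.

**Route**

Step 1
Reactants: 1 methyl 2,4-dihydroxy-3,6-dimethylbenzoate
Product: 2 methyl 5-formyl-2,4-dihydroxy-3,6-dimethylbenzoate
Conditions: Cl2CHOMe, TiCl4, CH2Cl2, 0 °C; then aq. HCl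
Reagents that add atoms: dichloromethyl methyl ether, COC(Cl)Cl; water, O
Why: Rieche formylation (electrophilic aromatic substitution) can only attack C5, the single unsubstituted ring carbon, which is ortho to one hydroxyl and para to the other; no stereocentre is formed.

Step 2
Reactants: 2 methyl 5-formyl-2,4-dihydroxy-3,6-dimethylbenzoate
Product: 3 methyl 2,4-dihydroxy-3,5,6-trimethylbenzoate
Conditions: Et3SiH, CF3CO2H, CH2Cl2, rt
Reagents that add atoms: none
Why: Ionic hydrogenation: the hydroxy-stabilised benzylic cation from the protonated aldehyde takes hydride from Et3SiH twice, giving the aryl methyl group without touching the ester.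

Step 3
Reactants: 4 methyl 2-oxocyclohexane-1-carboxylate
Product: 5 methyl (S)-2-oxo-1-(prop-2-en-1-yl)cyclohexane-1-carboxylate
Conditions: allyl acetate, [Pd(C3H5)Cl]2 (1 mol%), (R,R)-DACH-phenyl Trost ligand (3 mol%), tetramethylguanidine, toluene, 0 °C
Reagents that add atoms: allyl acetate, C=CCOC(C)=O
Why: Tsuji–Trost asymmetric allylic alkylation: the guanidinium enolate of the β-keto ester attacks the π-allylpalladium complex inside the chiral pocket of the Trost ligand, which differentiates the enolate faces and should set quaternary C9 as (S).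

Step 4
Reactants: 5 methyl (S)-2-oxo-1-(prop-2-en-1-yl)cyclohexane-1-carboxylate
Product: 6 methyl (S)-2-oxo-1-[(E)-prop-1-en-1-yl]cyclohexane-1-carboxylate
Conditions: RuHCl(CO)(PPh3)3 (2 mol%), toluene, 80 °C
Reagents that add atoms: none
Why: Ruthenium hydride-catalysed alkene isomerisation (hydrometalation/β-hydride elimination) moves the double bond one position to the more stable (E)-propenyl isomer and must stop there because C9 carries no hydrogen.

Step 5
Reactants: 6 methyl (S)-2-oxo-1-[(E)-prop-1-en-1-yl]cyclohexane-1-carboxylate
Product: 9 methyl (S)-3-methylidene-2-oxo-1-[(E)-prop-1-en-1-yl]cyclohexane-1-carboxylate, via Mannich base 7 (not isolated), via ammonium iodide 8 (not isolated)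
Conditions: LiN(iPr)2, THF, −78 °C; CH2=NMe2+ I−, −78 to 0 °C; MeI, rt; aq. NaHCO3, rt
Reagents that add atoms: Eschenmoser's salt, C=[N+](C)C.[I-]
Why: C21 is the only enolisable position (C9 is quaternary), so its lithium enolate undergoes a Mannich reaction with Eschenmoser's salt and the quaternised amine is lost by β-elimination to give the α-methylene ketone.

Step 6
Reactants: 9 methyl (S)-3-methylidene-2-oxo-1-[(E)-prop-1-en-1-yl]cyclohexane-1-carboxylate
Product: 10 methyl (1S,2R)-2-hydroxy-2-methyl-3-methylidene-1-[(E)-prop-1-en-1-yl]cyclohexane-1-carboxylate (OH cis to propenyl)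
Conditions: MeMgBr, CeCl3, THF, −78 °C; aq. NH4Cl
Reagents that add atoms: methylmagnesium bromide, C[Mg]Br
Why: Organocerium 1,2-addition to the ketone (faster than to the hindered ester, not conjugate) under Cram chelate control: the metal bridges the ketone and ester carbonyls, which puts the propenyl group axial, so methyl should enter anti to it and give C22 with OH cis to propenyl and methyl cis to the ester.

Step 7
Reactants: 10 methyl (1S,2R)-2-hydroxy-2-methyl-3-methylidene-1-[(E)-prop-1-en-1-yl]cyclohexane-1-carboxylate
Product: 11 triethylsilyl ether of 10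
Conditions: Et3SiOTf, 2,6-lutidine, CH2Cl2, −78 to 0 °C
Reagents that add atoms: triethylsilyl triflate, CC[Si](CC)(CC)OS(=O)(=O)C(F)(F)F
Why: Silyl triflate/lutidine silylation is strong enough for the hindered tertiary alcohol, and the ether prevents retro-aldol cleavage once C12 is a ketone.

Step 8
Reactants: 11 triethylsilyl ether of 10
Product: 12 methyl (1S,2R)-4-hydroxy-2-methyl-3-methylidene-1-[(E)-prop-1-en-1-yl]-2-(triethylsilyloxy)cyclohexane-1-carboxylate (C12 epimers)
Conditions: SeO2 (0.5 equiv), t-BuOOH, CH2Cl2, rt
Reagents that add atoms: selenium dioxide, O=[Se]=O; tert-butyl hydroperoxide, CC(C)(C)OO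
Why: Selenium dioxide allylic oxidation (ene reaction then [2,3]-sigmatropic shift) of the 1,1-disubstituted alkene at C12, its only allylic CH2, whereas the propenyl group would have to bond selenium at the neopentyl carbon C8; the new C12 carbinol forms as a mixture that is removed in step 9.

Step 9
Reactants: 12 allylic alcohol (C12 epimers)
Product: 13 methyl (1S,2R)-2-methyl-3-methylidene-4-oxo-1-[(E)-prop-1-en-1-yl]-2-(triethylsilyloxy)cyclohexane-1-carboxylate (ring B enone)
Conditions: Dess–Martin periodinane, NaHCO3, CH2Cl2, rt
Reagents that add atoms: none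
Why: Dess–Martin oxidation of the secondary allylic alcohol gives the exocyclic enone under neutral buffered conditions that leave the silyl ether and both alkenes alone.

Step 10
Reactants: 3 methyl 2,4-dihydroxy-3,5,6-trimethylbenzoate; 13 ring B enone
Product: 14 Michael adduct: ring B ketone joined at C21 through C20H2 to the dearomatised benzoate ring (C18 quaternary, C16 ketone, C31 enol, C30 CO2Me), with C18 and C21 as in the target (C20 cis to propenyl and to OSiEt3)
Conditions: 3 (1.2 equiv), DBU, MeCN, 0 °C to rt; aq. citric acid
Reagents that add atoms: none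
Why: Dearomative Michael addition: the phenolate of 3 attacks the unhindered methylene terminus C20 through ring carbon C18, and because DBU keeps the addition reversible the material should drain to the C18 adduct, the only C-adduct whose ring can relax to a cyclic 2-methyl-1,3-diketonate; C18 forms without facial control and C21 by protonation then DBU equilibration (expected to favour, only moderately, the C20 arm equatorial and cis to the equatorial propenyl group), so isomer 14 is separated and the other isomers are returned to the DBU equilibration (retro-Michael and enolisation).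

Step 11
Reactants: 14 Michael adduct
Product: 15 C12-methylene triene (14 with C12=C13H2 in place of C12=O)
Conditions: CH2Br2, Zn, TiCl4 (excess), THF–CH2Cl2, 0 °C to rt
Reagents that add atoms: dibromomethane, BrCBr
Why: Takai–Lombardo methylenation with the non-basic zinc/titanium reagent converts only the ketone (the esters are inert and the vinylogous acid merely consumes reagent) and does not epimerise C21 or eliminate the β-silyloxy group, so C21 is frozen.

Step 12
Reactants: 15 C12-methylene triene
Product: 18 C2 acrylate (C9 now carries CMe2–O–acryloyl; dienone enol free), via dilithium alkoxide 16 (not isolated), via bis-acrylate 17 (not isolated)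
Conditions: MeLi (6 equiv), CeCl3, THF, −78 to 0 °C; acryloyl chloride (4 equiv), −78 °C to rt; aq. NaHCO3–MeOH, 0 °C
Reagents that add atoms: methyllithium, C[Li]; acryloyl chloride, C=CC(=O)Cl
Why: Methyllithium first deprotonates the vinylogous acid, and the resulting lithium diketonate shields C16 and the ring ester, so that cerium-assisted double addition converts only the C9 ester into the tertiary alkoxide, which is acylated in situ (alkoxide acylation), the labile enol acrylate on the dienone being hydrolysed in the bicarbonate work-up.

Step 13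
Reactants: 18 C2 acrylate
Product: 19 spiro-lactone triene (ring A closed; Diels–Alder precursor)
Conditions: RuCl2(H2IMes)(=CH-C6H4-2-OiPr) (second-generation Hoveyda–Grubbs catalyst, 5 mol%), CH2Cl2, 40 °C
Reagents that add atoms: none
Why: Ring-closing metathesis between the acrylate and the propenyl group closes ring A as the six-membered Z-enoate lactone with loss of propene, while the exocyclic methylene (closure onto it would give a bridgehead alkene) and the tetrasubstituted dienone alkenes do not take part.

Step 14
Reactants: 19 spiro-lactone triene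
Product: 20 Diels–Alder adduct: cage β-keto ester (enol form), C22 OSiEt3
Conditions: toluene, BHT, 110 °C
Reagents that add atoms: none
Why: Intramolecular Diels–Alder reaction of a 6-(but-3-enyl)cyclohexa-2,4-dienone (isotwistane formation, inverse electron demand): the alkene can reach the diene C14=C31–C30=C25 only on the face that carries the C20 tether, so C25, C14 and C12 follow from C18, and only the cis fusion of ring B to the new cyclopentane, which requires the C18/C21 relationship of 19, is attainable.

Step 15
Reactants: 20 cage β-keto ester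
Product: 21 C31 hydroxy ester (trans; OH toward the C16 bridge, ester toward the C12 bridge)
Conditions: H2 (50 atm), RuCl2[(S)-BINAP](dmf)n (2 mol%), MeOH–CH2Cl2, 50 °C
Reagents that add atoms: none
Why: Noyori hydrogenation of an α-substituted β-keto ester with dynamic kinetic resolution: the keto ester chelates ruthenium, hydride passes to C31 on the face that carries the ester (giving the trans hydroxy ester), C30 epimerises through the enol, and the BINAP ligand should select the diastereomer with the ester on the C12 side, while the unchelated C16 ketone and the ring A enoate are not activated.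

Step 16
Reactants: 21 C31 hydroxy ester
Product: 22 C31 tert-butyldimethylsilyl ether methyl ester
Conditions: t-BuMe2SiOTf, 2,6-lutidine, CH2Cl2, 0 °C
Reagents that add atoms: tert-butyldimethylsilyl triflate, CC(C)(C)[Si](C)(C)OS(=O)(=O)C(F)(F)F
Why: Silyl triflate silylation of the hindered secondary alcohol protects C31–OH from oxidation and from competing as a ligand in step 18.

Step 17
Reactants: 22 C31 silyl ether methyl ester
Product: 23 C28 carboxylic acid with C26 methyl, C31 OSiMe2t-Bu, C22 OSiEt3 (key-step precursor)
Conditions: LiI, pyridine, 110 °C; then 1 M HCl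
Reagents that add atoms: none
Why: Nucleophilic ester demethylation (SN2 by iodide at O–CH3) is insensitive to the crowding around the carbonyl, leaves the tertiary-alkyl lactone untouched and avoids strongly basic conditions that could eliminate the β-silyloxy group or epimerise C30.

Step 18
Reactants: 23 C28 carboxylic acid
Product: 24 γ-lactone bis-silyl ether (target with C31 OSiMe2t-Bu and C22 OSiEt3)
Conditions: Pd(OAc)2 (10 mol%), N-acetyl-β-alanine (20 mol%), aq. t-BuOOH (3 equiv), CsHCO3, (CF3)2CHOH, 60 °C
Reagents that add atoms: none
Why: The carboxylate of 23 binds divalent palladium and, assisted by the mono-protected amino acid ligand, a C26–H bond is cleaved by concerted metalation–deprotonation through a six-membered palladacycle (Pd–O–C28–C30–C25–C26); t-BuOOH oxidises this to a tetravalent alkylpalladium species and C26–O27 reductive elimination releases the lactone. The closest known reaction type is the palladium-catalysed carboxylate-directed γ-C(sp3)–H lactonisation of aliphatic acids that carry a quaternary β-carbon. The γ-lactone ring (C25, C26, O27, C28, C30) closes in a 5-exo-tet sense by intramolecular C–O bond formation at the metalated methyl carbon. No stereocentre is created: C25 and C30 are already in place and a cis ring fusion is the only geometry the bicyclo[2.2.2]octane allows. The step needs site selectivity only: C26 is the single γ carbon with hydrogen (C12, C14 and C18 are quaternary), the β C31–H is a hindered methine that should not cyclometalate, and both hydroxyls are silylated so that neither is oxidised.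

Step 19
Reactants: 24 γ-lactone bis-silyl ether
Product: 25 target (CNP0360620.3)
Conditions: HF·pyridine, THF, 0 °C to rt
Reagents that add atoms: none
Why: Fluoride-mediated desilylation removes both silyl ethers under acidic, non-nucleophilic conditions that spare the two lactones and cannot trigger retro-aldol cleavage.

**Compound list**

1 | methyl 2,4-dihydroxy-3,6-dimethylbenzoate | COC(=O)c1c(C)cc(O)c(C)c1O | starting material
2 | methyl 5-formyl-2,4-dihydroxy-3,6-dimethylbenzoate | COC(=O)c1c(C)c(C=O)c(O)c(C)c1O | intermediate
3 | methyl 2,4-dihydroxy-3,5,6-trimethylbenzoate | COC(=O)c1c(C)c(C)c(O)c(C)c1O | intermediate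
4 | methyl 2-oxocyclohexane-1-carboxylate | COC(=O)C1CCCCC1=O | starting material
5 | methyl (S)-2-oxo-1-(prop-2-en-1-yl)cyclohexane-1-carboxylate | C=CC[C@@]1(C(=O)OC)CCCCC1=O | intermediate
6 | methyl (S)-2-oxo-1-[(E)-prop-1-en-1-yl]cyclohexane-1-carboxylate | C/C=C/[C@@]1(C(=O)OC)CCCCC1=O | intermediate
7 | Mannich base, methyl (1S)-3-[(dimethylamino)methyl]-2-oxo-1-[(E)-prop-1-en-1-yl]cyclohexane-1-carboxylate (not isolated) | C/C=C/[C@@]1(C(=O)OC)CCCC(CN(C)C)C1=O | intermediate
8 | trimethylammonium iodide of 7 (not isolated) | C/C=C/[C@@]1(C(=O)OC)CCCC(C[N+](C)(C)C)C1=O.[I-] | intermediate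
9 | methyl (S)-3-methylidene-2-oxo-1-[(E)-prop-1-en-1-yl]cyclohexane-1-carboxylate | C/C=C/[C@@]1(C(=O)OC)CCCC(=C)C1=O | intermediate
10 | methyl (1S,2R)-2-hydroxy-2-methyl-3-methylidene-1-[(E)-prop-1-en-1-yl]cyclohexane-1-carboxylate | C/C=C/[C@@]1(C(=O)OC)CCCC(=C)[C@@]1(C)O | intermediate
11 | triethylsilyl ether of 10 | C/C=C/[C@@]1(C(=O)OC)CCCC(=C)[C@@]1(C)O[Si](CC)(CC)CC | intermediate
12 | C12 allylic alcohol of 11 (C12 epimers) | C/C=C/[C@@]1(C(=O)OC)CCC(O)C(=C)[C@@]1(C)O[Si](CC)(CC)CC | intermediate
13 | ring B enone, methyl (1S,2R)-2-methyl-3-methylidene-4-oxo-1-[(E)-prop-1-en-1-yl]-2-(triethylsilyloxy)cyclohexane-1-carboxylate | C/C=C/[C@@]1(C(=O)OC)CCC(=O)C(=C)[C@@]1(C)O[Si](CC)(CC)CC | intermediate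
14 | Michael adduct (ring B ketone linked C21–C20–C18 to the dearomatised benzoate; C18, C21 as in target) | C/C=C/[C@@]1(C(=O)OC)CCC(=O)[C@@H](C[C@@]2(C)C(=O)C(C)=C(O)C(C(=O)OC)=C2C)[C@@]1(C)O[Si](CC)(CC)CC | intermediate
15 | C12-methylene triene | C/C=C/[C@@]1(C(=O)OC)CCC(=C)[C@@H](C[C@@]2(C)C(=O)C(C)=C(O)C(C(=O)OC)=C2C)[C@@]1(C)O[Si](CC)(CC)CC | intermediate
16 | dilithium salt of the C2 tertiary alkoxide and dienone enolate (not isolated) | C/C=C/[C@@]1(C(C)(C)[O-])CCC(=C)[C@@H](C[C@@]2(C)C(=O)C(C)=C([O-])C(C(=O)OC)=C2C)[C@@]1(C)O[Si](CC)(CC)CC.[Li+].[Li+] | intermediate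
17 | bis-acrylate: C2 acrylate and enol acrylate at the C16 oxygen (not isolated) | C/C=C/[C@@]1(C(C)(C)OC(=O)C=C)CCC(=C)[C@@H](C[C@@]2(C)C(OC(=O)C=C)=C(C)C(=O)C(C(=O)OC)=C2C)[C@@]1(C)O[Si](CC)(CC)CC | intermediate
18 | C2 acrylate, dienone enol free | C/C=C/[C@@]1(C(C)(C)OC(=O)C=C)CCC(=C)[C@@H](C[C@@]2(C)C(=O)C(C)=C(O)C(C(=O)OC)=C2C)[C@@]1(C)O[Si](CC)(CC)CC | intermediate
19 | spiro-lactone triene (rings A and B, dienone, C12=C13) | CC1(C)OC(=O)C=C[C@]12CCC(=C)[C@H]([C@@]2(C)O[Si](CC)(CC)CC)C[C@@]3(C)C(=O)C(C)=C(O)C(C(=O)OC)=C3C | intermediate
20 | cage β-keto ester (enol form), C22 OSiEt3 | CC1(C)OC(=O)C=C[C@]12CC[C@]13C[C@]4(C)C(=O)[C@](C)(C[C@H]1[C@@]2(C)O[Si](CC)(CC)CC)[C@@]3(C)C(C(=O)OC)=C4O | intermediate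
21 | C31 hydroxy methyl ester | CC1(C)OC(=O)C=C[C@]12CC[C@]13C[C@]4(C)C(=O)[C@](C)(C[C@H]1[C@@]2(C)O[Si](CC)(CC)CC)[C@@]3(C)[C@H](C(=O)OC)[C@H]4O | intermediate
22 | C31 tert-butyldimethylsilyl ether methyl ester | CC1(C)OC(=O)C=C[C@]12CC[C@]13C[C@]4(C)C(=O)[C@](C)(C[C@H]1[C@@]2(C)O[Si](CC)(CC)CC)[C@@]3(C)[C@H](C(=O)OC)[C@H]4O[Si](C)(C)C(C)(C)C | intermediate
23 | C28 carboxylic acid with C26 methyl (key-step precursor) | CC1(C)OC(=O)C=C[C@]12CC[C@]13C[C@]4(C)C(=O)[C@](C)(C[C@H]1[C@@]2(C)O[Si](CC)(CC)CC)[C@@]3(C)[C@H](C(=O)O)[C@H]4O[Si](C)(C)C(C)(C)C | intermediate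
24 | γ-lactone bis-silyl ether (key-step product) | CC1(C)OC(=O)C=C[C@]12CC[C@]13C[C@]4(C)C(=O)[C@](C)(C[C@H]1[C@@]2(C)O[Si](CC)(CC)CC)[C@]31COC(=O)[C@@H]1[C@H]4O[Si](C)(C)C(C)(C)C | intermediate
25 | CNP0360620.3 | CC1(C)OC(=O)C=C[C@]12CC[C@]13C[C@]4(C)C(=O)[C@](C)(C[C@H]1[C@@]2(C)O)[C@]31COC(=O)[C@@H]1[C@H]4O | target

**Step count and risks**

Total steps: 19. Longest linear sequence: 17 steps (compound 4 to 25, steps 3–19).

Steps most likely to fail:

1. Step 10 (dearomative Michael coupling). The addition may go to the wrong ring carbon (C14) or to oxygen, the equilibrium may lie on the phenol side, and the lack of facial control at C18 together with only moderate control at C21 may leave little of the required isomer. Fallback: change from a reversible, thermodynamically controlled addition to an irreversible, kinetically controlled alkylation of a tied-back nucleophile. Setting out from 3 and 13, ester 3 is demethylated (LiI, pyridine) to 2,4-dihydroxy-3,5,6-trimethylbenzoic acid F1, which acetone with trifluoroacetic anhydride and trifluoroacetic acid converts into 7-hydroxy-2,2,5,6,8-pentamethyl-1,3-benzodioxin-4-one F2. Its lithium phenolate (LiN(SiMe3)2, THF, −78 °C), in which O17 is the only anionic oxygen and the ketal flanks C14, is added to enone 13 to give the dioxinone adduct F3. K2CO3 in methanol opens the dioxinone to the methyl ester enol, returning to the route at 14 (still followed by separation of the C18/C21 isomers).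

2. Step 18 (C–H lactonisation). Cyclopalladation may fail at the hindered bridgehead methyl, or the silyl ethers may be lost and the freed alcohols oxidised in the acidic fluorinated solvent. Fallback: an amidyl-radical 1,5-hydrogen transfer (Hofmann–Löffler–Freytag-type N-iodoamide photolysis) in place of palladium catalysis. Setting out from acid 23, the mixed anhydride (isobutyl chloroformate, N-methylmorpholine) with ammonia gives the primary amide F4. PhI(OAc)2 and I2 under visible light form the N-iodoamide, whose amidyl radical abstracts hydrogen from C26 through a six-membered transition state to give the C26 iodide F5, which cyclises on oxygen to the iminolactone F6. Mild aqueous hydrolysis gives lactone 24, where the route is rejoined.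

3. Step 15 (C31 reduction). Turnover may be poor at the ketone flanked by quaternary C14, the catalyst may be mismatched with the cage so that hydride arrives from the more open C16 side (giving the C31 epimer), or the ring A alkene may be saturated. Fallback: a biocatalytic reduction in place of the metal-catalysed hydrogenation. Setting out from 20, a ketoreductase panel (NADPH with glucose/glucose dehydrogenase recycling, aqueous buffer with co-solvent) is screened for dynamic reductive kinetic resolution of the β-keto ester to the (31R)-trans hydroxy ester, returning at 21; no new compound is made.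

Further compounds
F1 | step 10 | 2,4-dihydroxy-3,5,6-trimethylbenzoic acid | OC(=O)c1c(C)c(C)c(O)c(C)c1O
F2 | step 10 | 7-hydroxy-2,2,5,6,8-pentamethyl-4H-1,3-benzodioxin-4-one | CC1(C)Oc2c(C)c(O)c(C)c(C)c2C(=O)O1
F3 | step 10 | dioxinone Michael adduct (14 with C31–O and C28 tied as the acetonide) | C/C=C/[C@@]1(C(=O)OC)CCC(=O)[C@@H](C[C@@]2(C)C(=O)C(C)=C3OC(C)(C)OC(=O)C3=C2C)[C@@]1(C)O[Si](CC)(CC)CC
F4 | step 18 | C28 primary amide of 23 | CC1(C)OC(=O)C=C[C@]12CC[C@]13C[C@]4(C)C(=O)[C@](C)(C[C@H]1[C@@]2(C)O[Si](CC)(CC)CC)[C@@]3(C)[C@H](C(N)=O)[C@H]4O[Si](C)(C)C(C)(C)C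
F5 | step 18 | C26 iodide of amide F4 | CC1(C)OC(=O)C=C[C@]12CC[C@]13C[C@]4(C)C(=O)[C@](C)(C[C@H]1[C@@]2(C)O[Si](CC)(CC)CC)[C@@]3(CI)[C@H](C(N)=O)[C@H]4O[Si](C)(C)C(C)(C)C
F6 | step 18 | iminolactone (24 with C28=NH in place of C28=O) | CC1(C)OC(=O)C=C[C@]12CC[C@]13C[C@]4(C)C(=O)[C@](C)(C[C@H]1[C@@]2(C)O[Si](CC)(CC)CC)[C@]31COC(=N)[C@@H]1[C@H]4O[Si](C)(C)C(C)(C)C
F0 | step 15 | none | none
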